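The route rests on disconnecting the C4a–C5 bond of aromatic ring A. That ring is an acylphloroglucinol (oxygens on C5, C7 and C8a, the C4 acyl carbon on C4a), so it can be closed polyketide-style while C8 is still an sp3 carbon that already carries the prenyl group. In one operation, thermolysis of a dioxinone releases an acylketene whose terminal carbon (C5) bonds to C4a of a preformed (2S)-2-phenyl-2,3-dihydropyran-4-one (ring C), and tautomerisation delivers the 5,7-dihydroxy-8-prenylflavanone with no regioisomer possible. The precursor is that dihydropyranone carrying at C6 a CH(prenyl) group bonded to the dioxinone. O-Methylation and cis-selective hydride reduction finish the target.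

Key step: step 7

Remark: flavan numbering (O1, C2, C3, C4, C4a, C5 to C8, C8a) is applied to all intermediates; the target is the 2,4-cis isomer (2S,4S), and the carbon that becomes C8 is carried as both epimers from 5 to 12 because it ends as an aromatic carbon.

Step 1
Reactants: 1 2,2,6-trimethyl-4H-1,3-dioxin-4-one; 2 acetyl chloride
Product: 3 2,2-dimethyl-6-(2-oxopropyl)-4H-1,3-dioxin-4-one
Conditions: 1 (2 equiv), LiN(SiMe3)2 (2 equiv), THF, −78 °C; then 2 (1 equiv), −78 °C; aq NH4Cl
Reagents that add atoms: none
Why: Kinetic deprotonation of the 6-methyl group gives the lithium dienolate, which is C-acylated at its γ-carbon by the acid chloride (vinylogous Claisen-type acylation), the second equivalent of dienolate serving to deprotonate the more acidic keto-dioxinone as it forms.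

Step 2
Reactants: 3 2,2-dimethyl-6-(2-oxopropyl)-4H-1,3-dioxin-4-one; 4 prenyl bromide (1-bromo-3-methylbut-2-ene)
Product: 5 2,2-dimethyl-6-(6-methyl-2-oxohept-5-en-3-yl)-4H-1,3-dioxin-4-one (racemic)
Conditions: 4 (1.0 equiv), K2CO3, acetone, 0 °C → rt
Reagents that add atoms: none
Why: The methylene flanked by the ketone and the dioxinone ring is the most acidic site and its soft enolate is C-alkylated by the allylic bromide in an SN2 reaction (active-methylene alkylation), one equivalent of bromide limiting dialkylation; the new stereocentre is formed racemic, which is irrelevant because it later becomes aromatic C8.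

Step 3
Reactants: 6 methyl (S)-3-hydroxy-3-phenylpropanoate
Product: 7 methyl (S)-3-phenyl-3-(triethylsilyloxy)propanoate
Conditions: Et3SiCl, imidazole, CH2Cl2, 0 °C → rt
Reagents that add atoms: chlorotriethylsilane, CC[Si](CC)(CC)Cl
Why: Routine silylation of a secondary benzylic alcohol that does not touch the C–O bond, so the S configuration is kept, and that blocks retro-aldol cleavage and alkoxide chemistry in the two basic steps that follow.

Step 4
Reactants: 7 methyl (S)-3-phenyl-3-(triethylsilyloxy)propanoate
Product: 8 (S)-N-methoxy-N-methyl-3-phenyl-3-(triethylsilyloxy)propanamide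
Conditions: MeNH(OMe)·HCl (1.5 equiv), iPrMgCl (3 equiv), THF, −20 → 0 °C
Reagents that add atoms: N,O-dimethylhydroxylamine hydrochloride, CNOC.Cl
Why: The chloromagnesium amide generated from the hydroxylamine salt displaces methoxide from the ester at low temperature (Weinreb amide formation), conditions under which the β-silyloxy group is not eliminated and the stereocentre is not involved.

Step 5
Reactants: 5 2,2-dimethyl-6-(6-methyl-2-oxohept-5-en-3-yl)-4H-1,3-dioxin-4-one; 8 (S)-N-methoxy-N-methyl-3-phenyl-3-(triethylsilyloxy)propanamide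
Product: 9 6-[(10S)-2-methyl-6,8-dioxo-10-phenyl-10-(triethylsilyloxy)dec-2-en-5-yl]-2,2-dimethyl-4H-1,3-dioxin-4-one (both C5 epimers)
Conditions: 5 (1.3 equiv), LiN(iPr)2 (2.7 equiv), THF, −78 → −20 °C; then 8 (1.0 equiv), −78 → 0 °C; aq NH4Cl
Reagents that add atoms: none
Why: Two equivalents of amide base remove first the doubly activated methine proton and then a methyl proton of 5, and the more reactive terminal enolate carbon of this dianion adds to the Weinreb amide (crossed Claisen-type acylation of a dianion), the chelated tetrahedral adduct surviving until work-up so that neither over-addition nor quenching of the dianion by the product diketone occurs.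

Step 6
Reactants: 9 6-[(10S)-2-methyl-6,8-dioxo-10-phenyl-10-(triethylsilyloxy)dec-2-en-5-yl]-2,2-dimethyl-4H-1,3-dioxin-4-one
Product: 12 (2S)-6-[1-(2,2-dimethyl-4-oxo-4H-1,3-dioxin-6-yl)-4-methylpent-3-enyl]-2-phenyl-2,3-dihydro-4H-pyran-4-one (both epimers at the side-chain carbon), via hydroxy diketone 10 (not isolated), via cyclic hemiketal 11 (not isolated)
Conditions: HF·pyridine, THF, 0 °C → rt; then TsOH·H2O (0.1 equiv), CH2Cl2, 4 Å MS, rt
Reagents that add atoms: none
Why: Fluoride cleaves the silyl ether, the freed hydroxyl adds to the only carbonyl within six-membered reach (the future C8a) and the hemiketal loses water under mild sulfonic acid catalysis to give the conjugated vinylogous ester (cyclodehydration of a δ-hydroxy β-diketone), a sequence in which the benzylic C–O bond is never broken so that C2 stays S.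

Step 7
Reactants: 12 (2S)-6-[1-(2,2-dimethyl-4-oxo-4H-1,3-dioxin-6-yl)-4-methylpent-3-enyl]-2-phenyl-2,3-dihydro-4H-pyran-4-one
Product: 16 (2S)-5,7-dihydroxy-8-(3-methylbut-2-enyl)-2-phenyl-2,3-dihydro-4H-chromen-4-one, via acylketene 13 (not isolated), via hydroxy dienylketene 14 (not isolated), via cyclohexadienone 15 (not isolated)
Conditions: PhMe (0.002 M, slow addition of 12 to the hot solvent), 4 Å MS, Ar, 110 °C
Reagents that add atoms: none
Why: Proposed new method: at 110 °C the dioxinone should undergo retro-[4+2] loss of acetone to acylketene 13 (C7(=O)–C6H=C5=O), whose C8 hydrogen, activated by the C7 ketone and the C8a=C4a enol ether, can shift to oxygen to give the hydroxy dienylketene 14 (C4a=C8a–C8=C7–C6=C5=O). Thermally allowed disrotatory 6π-electrocyclisation (in polar terms, attack of the nucleophilic α-carbon C4a of the vinylogous ester on the ketene carbon) forms the C4a–C5 bond and closes carbocyclic ring A as cyclohexadienone 15, which enolises irreversibly to the phloroglucinol. The closest known reaction types are the thermolysis of dioxinones to acylketenes followed by biomimetic aromatisation to resorcylates, and the 6π ring closure of dienylketenes that completes vinylketene benzannulations; joining a ketene carbon to the α-carbon of a dihydropyranone in this way has not been shown. Ring A is closed as a six-membered all-carbon ring in the 6π-electrocyclic mode, and no stereocentre is created, since the stereogenic side-chain carbon (C8) and the transient C4a are both flattened on aromatisation. The step needs chemoselective intramolecular capture of the ketene at C4a, which the substrate secures because the O1–C8a bond is already in place, so that C4a is the only nucleophilic site within six-membered reach (capture by an oxygen would need a four- or eight-membered ring) and only the 8-prenyl isomer can arise, while high dilution and dry toluene suppress dimerisation and capture by water or by the product phenols. The neutral medium leaves the C2 stereocentre, which base would erase by opening ring C to the chalcone, untouched.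

Step 8
Reactants: 16 (2S)-5,7-dihydroxy-8-(3-methylbut-2-enyl)-2-phenyl-2,3-dihydro-4H-chromen-4-one
Product: 17 (2S)-5,7-dimethoxy-8-(3-methylbut-2-enyl)-2-phenyl-2,3-dihydro-4H-chromen-4-one
Conditions: MeI (10 equiv), Ag2O (3 equiv), CH2Cl2, 35 °C, dark
Reagents that add atoms: iodomethane, CI
Why: Silver oxide activates iodomethane and takes up the iodide, so both phenols, the free 7-hydroxyl first and the hydrogen-bonded 5-hydroxyl more slowly, are O-methylated (Purdie-type methylation) without the soluble strong base that would enolise C3 and open ring C to the chalcone.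

Step 9
Reactants: 17 (2S)-5,7-dimethoxy-8-(3-methylbut-2-enyl)-2-phenyl-2,3-dihydro-4H-chromen-4-one
Product: 18 (2S,4S)-5,7-dimethoxy-8-(3-methylbut-2-enyl)-2-phenyl-3,4-dihydro-2H-chromen-4-ol (2,4-cis; CNP0121542.2)
Conditions: NaBH4, MeOH–THF, 0 °C; neutral work-up
Reagents that add atoms: none
Why: Borohydride attacks the C4 carbonyl of the half-chair that has the 2-phenyl group equatorial along the axial trajectory (substrate-controlled ketone reduction, known for flavanones), which places the new hydroxyl equatorial and cis to phenyl and so sets C4 as S; a neutral work-up protects the electron-rich benzylic alcohol.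

Compound list
1 | 2,2,6-trimethyl-4H-1,3-dioxin-4-one | CC1=CC(=O)OC(C)(C)O1 | starting material
2 | acetyl chloride | CC(Cl)=O | starting material
3 | 2,2-dimethyl-6-(2-oxopropyl)-4H-1,3-dioxin-4-one | CC(=O)CC1=CC(=O)OC(C)(C)O1 | intermediate
4 | prenyl bromide (1-bromo-3-methylbut-2-ene) | CC(C)=CCBr | starting material
5 | 2,2-dimethyl-6-(6-methyl-2-oxohept-5-en-3-yl)-4H-1,3-dioxin-4-one (racemic) | CC(=O)C(CC=C(C)C)C1=CC(=O)OC(C)(C)O1 | intermediate
6 | methyl (S)-3-hydroxy-3-phenylpropanoate | O[C@H](c1ccccc1)CC(=O)OC | starting material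
7 | methyl (S)-3-phenyl-3-(triethylsilyloxy)propanoate | CC[Si](CC)(CC)O[C@H](c1ccccc1)CC(=O)OC | intermediate
8 | (S)-N-methoxy-N-methyl-3-phenyl-3-(triethylsilyloxy)propanamide | CC[Si](CC)(CC)O[C@H](c1ccccc1)CC(=O)N(C)OC | intermediate
9 | 6-[(10S)-2-methyl-6,8-dioxo-10-phenyl-10-(triethylsilyloxy)dec-2-en-5-yl]-2,2-dimethyl-4H-1,3-dioxin-4-one (both C5 epimers) | CC[Si](CC)(CC)O[C@H](c1ccccc1)CC(=O)CC(=O)C(CC=C(C)C)C1=CC(=O)OC(C)(C)O1 | intermediate
10 | hydroxy diketone, not isolated: 6-[(10S)-10-hydroxy-2-methyl-6,8-dioxo-10-phenyldec-2-en-5-yl]-2,2-dimethyl-4H-1,3-dioxin-4-one | O[C@H](c1ccccc1)CC(=O)CC(=O)C(CC=C(C)C)C1=CC(=O)OC(C)(C)O1 | intermediate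
11 | cyclic hemiketal, not isolated: 6-{1-[(6S)-2-hydroxy-4-oxo-6-phenyltetrahydro-2H-pyran-2-yl]-4-methylpent-3-enyl}-2,2-dimethyl-4H-1,3-dioxin-4-one | O=C1C[C@@H](c2ccccc2)OC(O)(C(CC=C(C)C)C2=CC(=O)OC(C)(C)O2)C1 | intermediate
12 | (2S)-6-[1-(2,2-dimethyl-4-oxo-4H-1,3-dioxin-6-yl)-4-methylpent-3-enyl]-2-phenyl-2,3-dihydro-4H-pyran-4-one (both epimers at the side-chain carbon; key-step precursor) | O=C1C=C(C(CC=C(C)C)C2=CC(=O)OC(C)(C)O2)O[C@H](c2ccccc2)C1 | intermediate
13 | acylketene, not isolated: 7-methyl-3-oxo-4-[(2S)-4-oxo-2-phenyl-3,4-dihydro-2H-pyran-6-yl]octa-1,6-dien-1-one | O=C1C=C(C(CC=C(C)C)C(=O)C=C=O)O[C@H](c2ccccc2)C1 | intermediate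
14 | hydroxy dienylketene, not isolated: 3-hydroxy-7-methyl-4-[(2S)-4-oxo-2-phenyl-3,4-dihydro-2H-pyran-6-yl]octa-1,3,6-trien-1-one | O=C1C=C(C(CC=C(C)C)=C(O)C=C=O)O[C@H](c2ccccc2)C1 | intermediate
15 | cyclohexadienone, not isolated: (2S)-7-hydroxy-8-(3-methylbut-2-enyl)-2-phenyl-2,3-dihydro-4H-chromene-4,5(4aH)-dione | O=C1C[C@@H](c2ccccc2)OC2=C(CC=C(C)C)C(O)=CC(=O)C12 | intermediate
16 | (2S)-5,7-dihydroxy-8-(3-methylbut-2-enyl)-2-phenyl-2,3-dihydro-4H-chromen-4-one (key-step product) | Oc1cc(O)c2c(c1CC=C(C)C)O[C@H](c1ccccc1)CC2=O | intermediate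
17 | (2S)-5,7-dimethoxy-8-(3-methylbut-2-enyl)-2-phenyl-2,3-dihydro-4H-chromen-4-one | COc1cc(OC)c2c(c1CC=C(C)C)O[C@H](c1ccccc1)CC2=O | intermediate
18 | (2S,4S)-5,7-dimethoxy-8-(3-methylbut-2-enyl)-2-phenyl-3,4-dihydro-2H-chromen-4-ol | COc1cc(OC)c2c(c1CC=C(C)C)O[C@H](c1ccccc1)C[C@@H]2O | target

Total step count: 9.
Longest linear sequence: 7 steps (steps 1, 2, 5, 6, 7, 8, 9 from 1; the branch from 6 through steps 3 and 4 is equally long).

Steps most likely to fail

1. Step 7 (proposed new method). The ketene may be consumed before the C4a–C5 bond forms: by dimerisation, by acylating the phenols of product already formed, by traces of water (hydrolysis and decarboxylation), or by intramolecular reaction with the prenyl double bond. Tautomerisation to the dienylketene may also be too slow at this temperature. The fallback uses known chemistry only; it sets out from prenyl bromide 4 and rejoins the route at 17, so step 8 is bypassed as well. Purchased 2,4,6-trihydroxyacetophenone is C-prenylated with 4 in aqueous KOH at 0 °C to give 1-[2,4,6-trihydroxy-3-(3-methylbut-2-enyl)phenyl]ethanone F1. Me2SO4 (2 equiv) and K2CO3 in acetone should etherify the 4-hydroxyl and the less hindered of the two chelated hydroxyls, giving 1-[2-hydroxy-4,6-dimethoxy-3-(3-methylbut-2-enyl)phenyl]ethanone F2. Heating with N,N-dimethylformamide dimethyl acetal gives (E)-3-(dimethylamino)-1-[2-hydroxy-4,6-dimethoxy-3-(3-methylbut-2-enyl)phenyl]prop-2-en-1-one F3, which closes with loss of dimethylamine in dilute HCl/CH2Cl2 to 5,7-dimethoxy-8-(3-methylbut-2-enyl)-4H-chromen-4-one F4. Asymmetric 1,4-addition of phenylboronic acid, catalysed by [Rh(OH)(cod)]2 and an electron-poor atropisomeric bisphosphine in the enantiomeric form that delivers the 2S product, then gives 17.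

2. Step 5. The strongly basic dianion may deprotonate the Weinreb amide next to its carbonyl, after which silanolate is eliminated to the cinnamamide; the second deprotonation of the hindered prenylated ketone may also be incomplete, so that conversion stalls. The fallback replaces the acylation by an aldol addition and an oxidation; it sets out from 7 and returns at 9. iBu2AlH (CH2Cl2, −78 °C) reduces 7 to (S)-3-phenyl-3-(triethylsilyloxy)propanal F5. The dianion of 5 (LiN(iPr)2, THF, −78 °C) adds to this aldehyde to give 6-[(10S)-8-hydroxy-2-methyl-6-oxo-10-phenyl-10-(triethylsilyloxy)dec-2-en-5-yl]-2,2-dimethyl-4H-1,3-dioxin-4-one F6 as a mixture of diastereomers. Dess–Martin periodinane then oxidises the carbinol to the 1,3-diketone 9.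

3. Step 8. Etherification of the hydrogen-bonded 5-hydroxyl may be sluggish, and forcing it invites enolisation at C3 with opening of ring C to the chalcone and loss of the C2 configuration. The fallback removes the hydrogen bond before the second methylation; it sets out from 16 and returns at 18. Me3SiCHN2 in MeOH–PhMe methylates only the free 7-hydroxyl to give (2S)-5-hydroxy-7-methoxy-8-(3-methylbut-2-enyl)-2-phenyl-2,3-dihydro-4H-chromen-4-one F7. NaBH4 (MeOH, 0 °C) reduces C4 to the cis alcohol (2S,4S)-7-methoxy-8-(3-methylbut-2-enyl)-2-phenyl-3,4-dihydro-2H-chromene-4,5-diol F8, whose 5-hydroxyl is now an ordinary phenol. MeI and K2CO3 in acetone at rt should then methylate this phenol selectively over the secondary alcohol to give 18.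

Further compounds
F1 | step 7 | 1-[2,4,6-trihydroxy-3-(3-methylbut-2-enyl)phenyl]ethanone | CC(=O)c1c(O)cc(O)c(CC=C(C)C)c1O
F2 | step 7 | 1-[2-hydroxy-4,6-dimethoxy-3-(3-methylbut-2-enyl)phenyl]ethanone | CC(=O)c1c(OC)cc(OC)c(CC=C(C)C)c1O
F3 | step 7 | (E)-3-(dimethylamino)-1-[2-hydroxy-4,6-dimethoxy-3-(3-methylbut-2-enyl)phenyl]prop-2-en-1-one | CN(C)/C=C/C(=O)c1c(OC)cc(OC)c(CC=C(C)C)c1O
F4 | step 7 | 5,7-dimethoxy-8-(3-methylbut-2-enyl)-4H-chromen-4-one | COc1cc(OC)c2c(c1CC=C(C)C)occc2=O
F5 | step 5 | (S)-3-phenyl-3-(triethylsilyloxy)propanal | CC[Si](CC)(CC)O[C@H](c1ccccc1)CC=O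
F6 | step 5 | 6-[(10S)-8-hydroxy-2-methyl-6-oxo-10-phenyl-10-(triethylsilyloxy)dec-2-en-5-yl]-2,2-dimethyl-4H-1,3-dioxin-4-one | CC[Si](CC)(CC)O[C@H](c1ccccc1)CC(O)CC(=O)C(CC=C(C)C)C1=CC(=O)OC(C)(C)O1
F7 | step 8 | (2S)-5-hydroxy-7-methoxy-8-(3-methylbut-2-enyl)-2-phenyl-2,3-dihydro-4H-chromen-4-one | COc1cc(O)c2c(c1CC=C(C)C)O[C@H](c1ccccc1)CC2=O
F8 | step 8 | (2S,4S)-7-methoxy-8-(3-methylbut-2-enyl)-2-phenyl-3,4-dihydro-2H-chromene-4,5-diol | COc1cc(O)c2c(c1CC=C(C)C)O[C@H](c1ccccc1)C[C@@H]2O
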